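**Plan**

- Numbering of the target: oxane O1, C2 (aryl), C3 (cinnamyl chain), C4, C5, C6; C7 is the carbinol carbon on C5. O1 lies between the benzylic C2 and the C6 methylene, so the ring O1–C2–C3–C4–C5–C6 is a cyclopentanone (C6=O, C2, C3, C4, C5) with one oxygen let into its C2–C6 bond.
- Retrosynthetic cuts, in order: the side-chain C=C (sulfone olefination); O1–C6 (ether closure of a 1,5-diol); O1–C2 (Baeyer–Villiger, back to the C2–C6 bond of the cyclopentanone); C5–C7 (aldol); C2–C6, C5–C6 and C3–C4 (alkyne + CO + ethylene); aryl–alkyne (Sonogashira).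
- Forward: aryl alkyne, cyclopentenone by [2+2+1], α′-aldol, all-cis cyclopentanone, ring expansion to the δ-lactone, reduction and re-closure to the oxane, then the styrenyl chain is joined and the silyl groups are removed.
- Stereochemistry: C5 and C7 from a reagent-controlled anti boron aldol; C2 and C3 from syn hydrogenation on the face away from the C5 substituent; retention in the C2 shift and in the ether closure; E-alkene from the Julia–Kocienski olefination.

Key step: step 8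

Abbreviations: TBS = tert-butyldimethylsilyl; TIPS = triisopropylsilyl; Ar = 4-(triisopropylsilyloxy)phenyl; PT = 1-phenyl-1H-tetrazol-5-yl; the atom labels O1 and C2–C7 are those of the target in every intermediate.

Assumption: the bromoborane made from (−)-menthone, bis{[(1R,2S,5R)-2-isopropyl-5-methylcyclohexyl]methyl}boron bromide, is taken to deliver the (5S,7R) aldol (attack on the Re face of the aldehyde); if analysis of the first run shows the mirror-image adduct, the antipodal reagent from (+)-menthone is used with no other change.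

**Route**

Step 1
Reactants: 1 4-iodophenol
Product: 2 (4-iodophenoxy)triisopropylsilane
Conditions: TIPSCl, imidazole, DMF, rt
Reagents that add atoms: triisopropylsilyl chloride, CC(C)[Si](Cl)(C(C)C)C(C)C
Why: Silyl ether formation on the phenol gives a TIPS aryl ether that should survive the basic, reductive, oxidative and mildly acidic steps ahead and still leave with fluoride at the end.

Step 2
Reactants: 2 (4-iodophenoxy)triisopropylsilane; 3 tert-butyl(but-3-yn-1-yloxy)dimethylsilane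
Product: 4 tert-butyldimethyl{[4-(4-triisopropylsilyloxyphenyl)but-3-yn-1-yl]oxy}silane
Conditions: PdCl2(PPh3)2 (cat.), CuI (cat.), Et3N, THF, rt
Reagents that add atoms: none
Why: Sonogashira coupling of an aryl iodide with a terminal alkyne runs at room temperature and joins the future C2 aryl group to the C2–C3 unit with its two-carbon chain.

Step 3
Reactants: 4 tert-butyldimethyl{[4-(4-triisopropylsilyloxyphenyl)but-3-yn-1-yl]oxy}silane; 5 ethylene
Product: 7 3-[2-(TBSO)ethyl]-2-Ar-cyclopent-2-en-1-one, via alkyne–hexacarbonyldicobalt complex 6 (not isolated)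
Conditions: Co2(CO)8, CH2Cl2, rt; then ethylene (6 bar), NMO, 4 Å MS, CH2Cl2, rt
Reagents that add atoms: dicobalt octacarbonyl (supplies the C6 carbonyl), O=C=[Co](=C=O)(=C=O)(=C=O)[Co](=C=O)(=C=O)(=C=O)=C=O
Why: Pauson–Khand [2+2+1] cycloaddition of the alkyne–cobalt complex with ethylene under N-oxide promotion builds the cyclopentenone, and as with other aryl alkyl alkynes the alkene should insert at the less hindered alkyl-bearing alkyne carbon so that the aryl group ends up at C2 next to the carbonyl.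

Step 4
Reactants: 8 4-hydroxybenzaldehyde
Product: 9 4-(triisopropylsilyloxy)benzaldehyde
Conditions: TIPSCl, imidazole, DMF, rt
Reagents that add atoms: triisopropylsilyl chloride, CC(C)[Si](Cl)(C(C)C)C(C)C
Why: The same phenol silylation as in step 1 gives the aldehyde used both in the aldol and in the final olefination.

Step 5
Reactants: 7 3-[2-(TBSO)ethyl]-2-Ar-cyclopent-2-en-1-one; 9 4-(triisopropylsilyloxy)benzaldehyde
Product: 11 (5S)-3-[2-(TBSO)ethyl]-5-[(R)-hydroxy(Ar)methyl]-2-Ar-cyclopent-2-en-1-one, via boron dienolate 10 (not isolated)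
Conditions: bis(menthylmethyl)boron bromide [from (−)-menthone], Et3N, CH2Cl2, −78 °C; then 9, −78 → −20 °C; pH 7 buffer, MeOH, H2O2, 0 °C
Reagents that add atoms: none
Why: In this boron-mediated asymmetric aldol reaction, amine-assisted enolisation takes the only sp3 α-carbon (C5), the ring-locked E-enol borinate reacts through a closed chair transition state to give the anti adduct, and the chiral menthylmethyl ligands on boron choose the enolate face so that C5 (S) and C7 (R) are set together.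

Step 6
Reactants: 11 (5S)-3-[2-(TBSO)ethyl]-5-[(R)-hydroxy(Ar)methyl]-2-Ar-cyclopent-2-en-1-one
Product: 12 (5S)-3-[2-(TBSO)ethyl]-5-[(R)-(TBSO)(Ar)methyl]-2-Ar-cyclopent-2-en-1-one
Conditions: TBSOTf, 2,6-lutidine, CH2Cl2, −78 → 0 °C
Reagents that add atoms: tert-butyldimethylsilyl triflate, CC(C)(C)[Si](C)(C)OS(=O)(=O)C(F)(F)F
Why: Silylation with the silyl triflate and a hindered base at low temperature caps the β-hydroxy ketone before retro-aldol or dehydration can set in and makes the C5 substituent bulky enough to steer the hydrogenation.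

Step 7
Reactants: 12 (5S)-3-[2-(TBSO)ethyl]-5-[(R)-(TBSO)(Ar)methyl]-2-Ar-cyclopent-2-en-1-one
Product: 13 (2R,3R,5S)-3-[2-(TBSO)ethyl]-5-[(R)-(TBSO)(Ar)methyl]-2-Ar-cyclopentan-1-one (all-cis)
Conditions: H2 (5 bar), 10% Pd/C, EtOAc, rt; filtered through Celite and used at once
Reagents that add atoms: none
Why: Heterogeneous catalytic hydrogenation adds both hydrogens syn to the tetrasubstituted enone on the face away from the bulky C5 substituent, as in the cis-selective hydrogenation of 2,3-disubstituted cyclopent-2-enones, so the C2 aryl group and the C3 chain should end up cis to each other and to the C5 substituent, and the neutral medium should spare the epimerisable C2 centre.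

Step 8
Reactants: 13 (2R,3R,5S)-3-[2-(TBSO)ethyl]-5-[(R)-(TBSO)(Ar)methyl]-2-Ar-cyclopentan-1-one
Product: 15 (3S,5R,6R)-5-[2-(TBSO)ethyl]-3-[(R)-(TBSO)(Ar)methyl]-6-Ar-tetrahydro-2H-pyran-2-one (all-cis δ-lactone), via Criegee adduct 14 (not isolated)
Conditions: mCPBA, NaHCO3, CH2Cl2, 0 °C → rt
Reagents that add atoms: 3-chloroperbenzoic acid, OOC(=O)c1cccc(Cl)c1
Why: Baeyer–Villiger oxidation: the peracid adds to the C6 carbonyl to give the Criegee adduct 14, and the C2–C6 bond anti-periplanar to the O–O bond shifts from C6 to oxygen as 3-chlorobenzoate leaves, so that the peroxide oxygen on C6 becomes O1 and gains its bond to C2 while C2–C6 is cleaved. The closest known reaction is the peracid oxidation of 2-arylcyclopentanones to 6-aryl-δ-valerolactones with migration of the benzylic carbon. The six-membered lactone ring is closed by ring expansion, a 1,2-shift that inserts one oxygen into the five-membered ring, and not by an exo or endo cyclisation. No stereocentre is created; the shift is suprafacial with retention at C2 and leaves C3, C5 and C7 untouched, so the all-cis array of 13 should pass unchanged into 15. The step needs migration of C2 in preference to C5, and the substrate secures this because C2 is secondary, benzylic and bound to a para-silyloxyphenyl ring that stabilises the electron-deficient transition state, whereas C5 is deactivated by the inductively withdrawing β-silyloxy group on C7. It also needs C2 not to epimerise before it migrates, which the bicarbonate buffer and the immediate use of 13 are meant to ensure.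

Step 9
Reactants: 15 (3S,5R,6R)-5-[2-(TBSO)ethyl]-3-[(R)-(TBSO)(Ar)methyl]-6-Ar-tetrahydro-2H-pyran-2-one
Product: 16 (1R,2R,4R)-2-[2-(TBSO)ethyl]-4-[(R)-(TBSO)(Ar)methyl]-1-Ar-pentane-1,5-diol
Conditions: LiBH4, THF, 0 °C → rt
Reagents that add atoms: none
Why: Hydride reduction of the lactone with lithium borohydride gives the 1,5-diol without touching the silyl ethers, breaks no bond at a stereocentre and removes the base-sensitive C5 α-proton situation quickly.

Step 10
Reactants: 16 (1R,2R,4R)-2-[2-(TBSO)ethyl]-4-[(R)-(TBSO)(Ar)methyl]-1-Ar-pentane-1,5-diol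
Product: 18 (2R,3R,5R)-3-[2-(TBSO)ethyl]-5-[(R)-(TBSO)(Ar)methyl]-2-Ar-tetrahydro-2H-pyran (all-cis), via primary tosylate 17 (not isolated)
Conditions: TsCl, Et3N, DMAP (cat.), CH2Cl2, 0 °C; then solvent change to THF, NaH, 0 °C → rt
Reagents that add atoms: none
Why: Selective sulfonylation of the primary C6 hydroxyl followed by intramolecular Williamson etherification (6-exo-tet SN2 at C6 by the C2 alkoxide) closes the oxane without breaking any bond at a stereocentre, so the C2 configuration is kept.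

Step 11
Reactants: 18 (2R,3R,5R)-3-[2-(TBSO)ethyl]-5-[(R)-(TBSO)(Ar)methyl]-2-Ar-tetrahydro-2H-pyran
Product: 19 2-{(2R,3R,5R)-5-[(R)-(TBSO)(Ar)methyl]-2-Ar-tetrahydro-2H-pyran-3-yl}ethan-1-ol
Conditions: CSA (cat.), MeOH/CH2Cl2 (1:1), 0 °C
Reagents that add atoms: none
Why: Acid-catalysed methanolysis (selective desilylation) should remove the unhindered primary TBS ether much faster than the hindered secondary benzylic one, while aryl silyl ethers are stable to mild acid.

Step 12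
Reactants: 19 2-{(2R,3R,5R)-5-[(R)-(TBSO)(Ar)methyl]-2-Ar-tetrahydro-2H-pyran-3-yl}ethan-1-ol
Product: 20 5-({2-[(2R,3R,5R)-5-[(R)-(TBSO)(Ar)methyl]-2-Ar-tetrahydro-2H-pyran-3-yl]ethyl}sulfanyl)-1-phenyl-1H-tetrazole
Conditions: 1-phenyl-1H-tetrazole-5-thiol, PPh3, DIAD, THF, 0 °C → rt
Reagents that add atoms: 1-phenyl-1H-tetrazole-5-thiol, Sc1nnnn1-c1ccccc1
Why: Mitsunobu thioetherification of a primary alcohol with the acidic tetrazole thiol is the standard entry to Julia–Kocienski sulfones and leaves the silyl ethers alone.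

Step 13
Reactants: 20 5-({2-[(2R,3R,5R)-5-[(R)-(TBSO)(Ar)methyl]-2-Ar-tetrahydro-2H-pyran-3-yl]ethyl}sulfanyl)-1-phenyl-1H-tetrazole
Product: 21 5-({2-[(2R,3R,5R)-5-[(R)-(TBSO)(Ar)methyl]-2-Ar-tetrahydro-2H-pyran-3-yl]ethyl}sulfonyl)-1-phenyl-1H-tetrazole
Conditions: (NH4)6Mo7O24·4H2O (cat.), 30% H2O2, EtOH/THF, 0 °C → rt
Reagents that add atoms: hydrogen peroxide, OO
Why: Molybdate-catalysed peroxide oxidation of the heteroaryl sulfide to the sulfone is routine and should not affect the silyl ethers or the benzylic ether.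

Step 14
Reactants: 21 5-({2-[(2R,3R,5R)-5-[(R)-(TBSO)(Ar)methyl]-2-Ar-tetrahydro-2H-pyran-3-yl]ethyl}sulfonyl)-1-phenyl-1H-tetrazole; 9 4-(triisopropylsilyloxy)benzaldehyde
Product: 23 (2R,3S,5R)-5-[(R)-(TBSO)(Ar)methyl]-2-Ar-3-[(E)-3-Ar-prop-2-en-1-yl]tetrahydro-2H-pyran, via potassium sulfonyl carbanion 22 (not isolated)
Conditions: KHMDS, DME, −60 °C; then 9, −60 °C → rt
Reagents that add atoms: none
Why: Julia–Kocienski olefination of a metalated alkyl PT sulfone with an electron-rich aromatic aldehyde proceeds by addition, Smiles rearrangement and loss of SO2 and the tetrazolone, and this pairing is the one that reliably gives the conjugated E-alkene.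

Step 15
Reactants: 23 (2R,3S,5R)-5-[(R)-(TBSO)(Ar)methyl]-2-Ar-3-[(E)-3-Ar-prop-2-en-1-yl]tetrahydro-2H-pyran
Product: 24 4-{(E)-3-[(2R,3S,5R)-5-[(R)-hydroxy(4-hydroxyphenyl)methyl]-2-(4-hydroxyphenyl)tetrahydro-2H-pyran-3-yl]prop-1-en-1-yl}phenol (CNP0182155.1)
Conditions: TBAF, AcOH (1:1), THF, 0 °C → rt
Reagents that add atoms: none
Why: Fluoride-mediated desilylation buffered with acetic acid should remove the three aryl TIPS groups and the benzylic TBS group under near-neutral conditions that avoid quinone methide formation at the para-hydroxybenzylic C2 and C7 positions.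

**Compound list**

1 | 4-iodophenol | Oc1ccc(I)cc1 | starting material
2 | (4-iodophenoxy)triisopropylsilane | CC(C)[Si](Oc1ccc(I)cc1)(C(C)C)C(C)C | intermediate
3 | tert-butyl(but-3-yn-1-yloxy)dimethylsilane (TBS ether of but-3-yn-1-ol, catalogue compound) | C#CCCO[Si](C)(C)C(C)(C)C | starting material
4 | tert-butyldimethyl{[4-(4-triisopropylsilyloxyphenyl)but-3-yn-1-yl]oxy}silane | CC(C)(C)[Si](C)(C)OCCC#Cc1ccc(O[Si](C(C)C)(C(C)C)C(C)C)cc1 | intermediate
5 | ethylene | C=C | starting material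
6 | hexacarbonyldicobalt complex of alkyne 4 (C2Co2 tetrahedrane, three CO on each cobalt; formed in the flask) | CC(C)(C)[Si](C)(C)OCCC12C3(c4ccc(O[Si](C(C)C)(C(C)C)C(C)C)cc4)[Co]1(=C=O)(=C=O)(=C=O)[Co]23(=C=O)(=C=O)=C=O | intermediate
7 | 3-[2-(TBSO)ethyl]-2-Ar-cyclopent-2-en-1-one | O=C1CCC(CCO[Si](C)(C)C(C)(C)C)=C1c1ccc(O[Si](C(C)C)(C(C)C)C(C)C)cc1 | intermediate
8 | 4-hydroxybenzaldehyde | O=Cc1ccc(O)cc1 | starting material
9 | 4-(triisopropylsilyloxy)benzaldehyde | O=Cc1ccc(O[Si](C(C)C)(C(C)C)C(C)C)cc1 | intermediate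
10 | boron dienolate of 7: C6–O–B[CH2-(1R,2S,5R)-menthyl]2 with C5=C6 and C2=C3 double bonds (formed in the flask) | CC(C)(C)[Si](C)(C)OCCC1=C(c2ccc(O[Si](C(C)C)(C(C)C)C(C)C)cc2)C(OB(C[C@@H]2C[C@H](C)CC[C@H]2C(C)C)C[C@@H]2C[C@H](C)CC[C@H]2C(C)C)=CC1 | intermediate
11 | (5S)-3-[2-(TBSO)ethyl]-5-[(R)-hydroxy(Ar)methyl]-2-Ar-cyclopent-2-en-1-one (anti aldol) | O=C1C(c2ccc(O[Si](C(C)C)(C(C)C)C(C)C)cc2)=C(CCO[Si](C)(C)C(C)(C)C)C[C@H]1[C@@H](O)c1ccc(O[Si](C(C)C)(C(C)C)C(C)C)cc1 | intermediate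
12 | (5S)-3-[2-(TBSO)ethyl]-5-[(R)-(TBSO)(Ar)methyl]-2-Ar-cyclopent-2-en-1-one | O=C1C(c2ccc(O[Si](C(C)C)(C(C)C)C(C)C)cc2)=C(CCO[Si](C)(C)C(C)(C)C)C[C@H]1[C@@H](O[Si](C)(C)C(C)(C)C)c1ccc(O[Si](C(C)C)(C(C)C)C(C)C)cc1 | intermediate
13 | (2R,3R,5S)-3-[2-(TBSO)ethyl]-5-[(R)-(TBSO)(Ar)methyl]-2-Ar-cyclopentan-1-one (all-cis) | O=C1[C@@H](c2ccc(O[Si](C(C)C)(C(C)C)C(C)C)cc2)[C@@H](CCO[Si](C)(C)C(C)(C)C)C[C@H]1[C@@H](O[Si](C)(C)C(C)(C)C)c1ccc(O[Si](C(C)C)(C(C)C)C(C)C)cc1 | intermediate
14 | Criegee adduct of 13: C6 carries OH and the 3-chlorobenzoylperoxy group, C6 configuration undefined, C2, C3, C5 and C7 as in 13 (formed in the flask) | OC1(OOC(=O)c2cccc(Cl)c2)[C@@H](c2ccc(O[Si](C(C)C)(C(C)C)C(C)C)cc2)[C@@H](CCO[Si](C)(C)C(C)(C)C)C[C@H]1[C@@H](O[Si](C)(C)C(C)(C)C)c1ccc(O[Si](C(C)C)(C(C)C)C(C)C)cc1 | intermediate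
15 | (3S,5R,6R)-5-[2-(TBSO)ethyl]-3-[(R)-(TBSO)(Ar)methyl]-6-Ar-tetrahydro-2H-pyran-2-one (all-cis δ-lactone) | CC(C)(C)[Si](C)(C)OCC[C@H]1C[C@@H]([C@@H](O[Si](C)(C)C(C)(C)C)c2ccc(O[Si](C(C)C)(C(C)C)C(C)C)cc2)C(=O)O[C@H]1c1ccc(O[Si](C(C)C)(C(C)C)C(C)C)cc1 | intermediate
16 | (1R,2R,4R)-2-[2-(TBSO)ethyl]-4-[(R)-(TBSO)(Ar)methyl]-1-Ar-pentane-1,5-diol | CC(C)(C)[Si](C)(C)OCC[C@@H](C[C@@H]([C@@H](O[Si](C)(C)C(C)(C)C)c1ccc(O[Si](C(C)C)(C(C)C)C(C)C)cc1)CO)[C@@H](O)c1ccc(O[Si](C(C)C)(C(C)C)C(C)C)cc1 | intermediate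
17 | primary (C6) 4-methylbenzenesulfonate of diol 16 (formed in the flask) | CC(C)(C)[Si](C)(C)OCC[C@@H](C[C@@H]([C@@H](O[Si](C)(C)C(C)(C)C)c1ccc(O[Si](C(C)C)(C(C)C)C(C)C)cc1)COS(=O)(=O)c1ccc(C)cc1)[C@@H](O)c1ccc(O[Si](C(C)C)(C(C)C)C(C)C)cc1 | intermediate
18 | (2R,3R,5R)-3-[2-(TBSO)ethyl]-5-[(R)-(TBSO)(Ar)methyl]-2-Ar-tetrahydro-2H-pyran (all-cis) | CC(C)(C)[Si](C)(C)OCC[C@H]1C[C@@H]([C@@H](O[Si](C)(C)C(C)(C)C)c2ccc(O[Si](C(C)C)(C(C)C)C(C)C)cc2)CO[C@H]1c1ccc(O[Si](C(C)C)(C(C)C)C(C)C)cc1 | intermediate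
19 | 2-{(2R,3R,5R)-5-[(R)-(TBSO)(Ar)methyl]-2-Ar-tetrahydro-2H-pyran-3-yl}ethan-1-ol | OCC[C@H]1C[C@@H]([C@@H](O[Si](C)(C)C(C)(C)C)c2ccc(O[Si](C(C)C)(C(C)C)C(C)C)cc2)CO[C@H]1c1ccc(O[Si](C(C)C)(C(C)C)C(C)C)cc1 | intermediate
20 | PT sulfide of 19: 5-({2-[(2R,3R,5R)-5-[(R)-(TBSO)(Ar)methyl]-2-Ar-tetrahydro-2H-pyran-3-yl]ethyl}sulfanyl)-1-phenyl-1H-tetrazole | c1ccccc1-n1nnnc1SCC[C@H]1C[C@@H]([C@@H](O[Si](C)(C)C(C)(C)C)c2ccc(O[Si](C(C)C)(C(C)C)C(C)C)cc2)CO[C@H]1c1ccc(O[Si](C(C)C)(C(C)C)C(C)C)cc1 | intermediate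
21 | PT sulfone: 5-({2-[(2R,3R,5R)-5-[(R)-(TBSO)(Ar)methyl]-2-Ar-tetrahydro-2H-pyran-3-yl]ethyl}sulfonyl)-1-phenyl-1H-tetrazole | O=S(=O)(CC[C@H]1C[C@@H]([C@@H](O[Si](C)(C)C(C)(C)C)c2ccc(O[Si](C(C)C)(C(C)C)C(C)C)cc2)CO[C@H]1c1ccc(O[Si](C(C)C)(C(C)C)C(C)C)cc1)c1nnnn1-c1ccccc1 | intermediate
22 | potassium salt of sulfone 21 deprotonated at the carbon next to sulfur (formed in the flask) | [K+].O=S(=O)([CH-]C[C@H]1C[C@@H]([C@@H](O[Si](C)(C)C(C)(C)C)c2ccc(O[Si](C(C)C)(C(C)C)C(C)C)cc2)CO[C@H]1c1ccc(O[Si](C(C)C)(C(C)C)C(C)C)cc1)c1nnnn1-c1ccccc1 | intermediate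
23 | (2R,3S,5R)-5-[(R)-(TBSO)(Ar)methyl]-2-Ar-3-[(E)-3-Ar-prop-2-en-1-yl]tetrahydro-2H-pyran | CC(C)[Si](Oc1ccc(/C=C/C[C@H]2C[C@@H]([C@@H](O[Si](C)(C)C(C)(C)C)c3ccc(O[Si](C(C)C)(C(C)C)C(C)C)cc3)CO[C@H]2c2ccc(O[Si](C(C)C)(C(C)C)C(C)C)cc2)cc1)(C(C)C)C(C)C | intermediate
24 | 4-{(E)-3-[(2R,3S,5R)-5-[(R)-hydroxy(4-hydroxyphenyl)methyl]-2-(4-hydroxyphenyl)tetrahydro-2H-pyran-3-yl]prop-1-en-1-yl}phenol (CNP0182155.1) | Oc1ccc(/C=C/C[C@H]2C[C@@H]([C@@H](O)c3ccc(O)cc3)CO[C@H]2c2ccc(O)cc2)cc1 | target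

**Step count**

Total steps: 15. Longest linear sequence: 14 steps (steps 1–3 and 5–15, from 4-iodophenol).

**Steps most likely to fail**

1. Step 5. The boron ligands may discriminate the enolate faces incompletely, and enolisation may stray to the γ-positions instead of C5. The fallback sets out from 7 and comes back at 11. Enone 7 is enolised with dicyclohexylboron chloride and triethylamine to the achiral dicyclohexylboron dienolate F1. F1 adds to 9 and, after oxidative work-up, should give the racemic anti aldol, that is 11 mixed with its mirror image, the (5R,7S) aldol F2. An acylative kinetic resolution follows (isobutyric anhydride, i-Pr2NEt, and the benzotetramisole enantiomer that acylates the (7S) carbinol faster, expected by analogy with 1-arylalkanols to be the (S)-catalyst). It turns F2 into the isobutyrate of the (5R,7S) aldol F3 and leaves 11, which is separated by chromatography and enters step 6.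

2. Step 7. The two faces of the enone may be poorly distinguished on the catalyst surface, reduction of the tetrasubstituted alkene may stall, the benzylic C7–O bond may undergo hydrogenolysis, or C2 may epimerise by enolisation on the catalyst. The fallback sets out from 12 and comes back at 13, with hydride and proton delivered separately. Conjugate reduction of 12 with hexameric (triphenylphosphine)copper hydride in the presence of TMSCl should place hydride on C3 anti to the C5 substituent and trap the enolate as the trimethylsilyl enol ether F4. Methyllithium then releases the lithium enolate F5, which is protonated at −78 °C with ethyl salicylate on the face away from the now cis C3 and C5 substituents to give 13.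

3. Step 3. The cycloaddition of the internal alkyne complex with ethylene may be slow, the cobalt complex may decompose under the N-oxide, and some of the regioisomeric enone may form. The fallback sets out from 4 and comes back at 7. The zirconocene–ethylene complex generated from Cp2ZrCl2 and two equivalents of EtMgBr couples with 4 to the 2-Ar-3-[2-(TBSO)ethyl]zirconacyclopent-2-ene F6, with the aryl-bearing carbon bound to zirconium. Carbonylation (CO, 1 atm) followed by iodine should release 7 with the aryl group next to the carbonyl.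

**Further compounds**

F1 | step 5 | dicyclohexylboron dienolate of 7 (C6–O–B(cyclohexyl)2, C5=C6 and C2=C3 double bonds) | CC(C)(C)[Si](C)(C)OCCC1=C(c2ccc(O[Si](C(C)C)(C(C)C)C(C)C)cc2)C(OB(C2CCCCC2)C2CCCCC2)=CC1
F2 | step 5 | (5R)-3-[2-(TBSO)ethyl]-5-[(S)-hydroxy(Ar)methyl]-2-Ar-cyclopent-2-en-1-one (mirror image of 11) | O=C1C(c2ccc(O[Si](C(C)C)(C(C)C)C(C)C)cc2)=C(CCO[Si](C)(C)C(C)(C)C)C[C@@H]1[C@H](O)c1ccc(O[Si](C(C)C)(C(C)C)C(C)C)cc1
F3 | step 5 | isobutyrate of the (5R,7S) aldol F2 at the C7 oxygen | O=C1C(c2ccc(O[Si](C(C)C)(C(C)C)C(C)C)cc2)=C(CCO[Si](C)(C)C(C)(C)C)C[C@@H]1[C@H](OC(=O)C(C)C)c1ccc(O[Si](C(C)C)(C(C)C)C(C)C)cc1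
F4 | step 7 | trimethylsilyl enol ether of 13 (C2=C6 double bond, C6–OSiMe3; C3, C5 and C7 as in 13) | C[Si](C)(C)OC1=C(c2ccc(O[Si](C(C)C)(C(C)C)C(C)C)cc2)[C@@H](CCO[Si](C)(C)C(C)(C)C)C[C@H]1[C@@H](O[Si](C)(C)C(C)(C)C)c1ccc(O[Si](C(C)C)(C(C)C)C(C)C)cc1
F5 | step 7 | lithium enolate of 13 (C2=C6 double bond; C3, C5 and C7 as in 13) | [Li+].[O-]C1=C(c2ccc(O[Si](C(C)C)(C(C)C)C(C)C)cc2)[C@@H](CCO[Si](C)(C)C(C)(C)C)C[C@H]1[C@@H](O[Si](C)(C)C(C)(C)C)c1ccc(O[Si](C(C)C)(C(C)C)C(C)C)cc1
F6 | step 3 | 1,1-bis(cyclopentadienyl)-2-Ar-3-[2-(TBSO)ethyl]-1-zirconacyclopent-2-ene | [CH-]1C=CC=C1.[CH-]1C=CC=C1.[Zr+2]1CCC(CCO[Si](C)(C)C(C)(C)C)=C1c1ccc(O[Si](C(C)C)(C(C)C)C(C)C)cc1
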